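The constants used here belong to no real substance; the run is a simulation.

A small charge of solid substrate, 0.12 M against a solubility of 0.31 M, can go wholly into solution; these flasks ask what larger charges do to the target.

    dissolved substrate + target → side product (k1 = 0.198 /M/s)
    dissolved substrate + coupling partner → target (k2 = 0.168 /M/s)
    solid substrate ⇌ dissolved substrate, rate k3*(cs3 - [dissolved substrate]) while solid is left; crystals form when [dissolved substrate] > cs3 (cs3 = 0.31 M, k3 = 0.122 /s)
    coupling partner + protic impurity → quenched reagent (k4 = 0.119 /M/s)
    2 coupling partner → self-condensation product (k5 = 0.176 /M/s)

the same everywhere: coupling partner 1.20 equiv; protic impurity 0.0500 M; time 80 s
- east: solid substrate 0.12 M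
- south-west: solid substrate 0.25 M
- north-east: solid substrate 0.50 M

- in percentages every species weighs as the solid substrate in it: one side product counts as two
- where a step has two of a species, its rate is k times that concentration squared, and two are used at each turn
- as a solid, counted per litre of solution: solid substrate
- at the start none of the solid substrate is in solution
- "hardly changes" means that all values lie within two and a half points (for a concentration: within two and a half percent of the largest)
- run time (east): 80 s

- [target] at the end for east, south-west, north-east, in this order
- the course of these numbers from the first flask to the last (falls all the way / falls, then rises / rises, then falls / hardly changes / rises all the way)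

Write A for dissolved substrate, B for coupling partner and P for target, with brackets for concentrations, and kc and ks for the constants of coupling and of side-product formation. Target is made at kc[A][B] and eaten at ks[A][P], so [A] stands in both rates and cancels from their ratio. The constants give kc/ks = 0.848, and that figure times [B]/[P] is the balance M. Target grows while M is above one and falls once M is below one. M starts without limit, since [P] is zero, and drifts down as B is lost and P accumulates. The loss step taken on its own, with [A] held, is pseudo-first-order in target with half-life ln(2)/(ks[A]); B's feed offsets part of that loss while M stays near one.

| flask | B, first half-life by self-condensation | P, half-life with [A] at the lesser of charge and solubility |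
|---|---|---|
| east | 19.7 s | 29.2 s |
| south-west | 9.47 s | 14.0 s |
| north-east | 4.73 s | 11.3 s |

With the charge fully dissolved, in east and south-west alike, coupling starts at 0.398 of the pace of B's loss to self-condensation, so the larger charge of south-west should make more target. In north-east [B] is twice that of south-west, but [A] stops at the solubility, so the figure drops to 0.247, and target's half-life is shorter than in south-west. A rough index for ordering the flasks, and no concentration, is the charge times that figure times B's half-life over target's: 0.0323 M for east, 0.0672 M for south-west and 0.0517 M for north-east. This reckoning gives no concentrations and commits to this course: rises, then falls.

The forecast gave 0.021 M, 0.024 M and 0.016 M, in its words “a slight rise then a fall”, hence rises, then falls.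

The simulation gives 0.0206 M, 0.0238 M and 0.0104 M, so the course rises, then falls.

In east, coupling ran while B stood, half of its turnover done by 15.4 s, and at 40.0 s B was down to 19.2% of its charge with target at 20.0%, a balance of 0.978. Side product then grew to 38.6% in east while target slipped to 17.2%, the balance ending at 0.493. In north-east the balance was already 0.444 at 40.0 s and 0.245 at 80.0 s, with target falling from 8.22% to 2.09% of the charge.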